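I started from the last reading. The flasks asked about differ in how the liquids go in, and I wanted one number to carry across them.

| flask | starting material | second substrate | solid reagent | remark | time |
|---|---|---|---|---|---|
| blue | 20 mM | 40 mM | 22 mM | run made earlier |  |
| green | 30 mM | 40 mM | 22 mM | run made earlier |  |
| zeta | 20 mM | 40.0 mM | 22.0 mM | everything together at the start | 15 min |
| delta | 20 mM (in portions, 3, over 12 min) | 40.0 mM | 22.0 mM | first portion at the start, last at 12 min | 15 min |
| eta | 20 mM | 40.0 mM (fed, over 12 min) | 22.0 mM | all else is in the flask from the start; the feed brings no volume worth counting | 15 min |
| beta | 20 mM (fed, over 12 min) | 40.0 mM | 22.0 mM | all else is in the flask from the start; the feed brings no volume worth counting | 15 min |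
| alpha | 20 mM (fed, over 3.0 min) | 40.0 mM | 22.0 mM | all else is in the flask from the start; the feed brings no volume worth counting | 15 min |

blue run (percent of the starting material charged)

| time / min | target / % |
|---|---|
| 1.33 | 0 |
| 2.00 | 2 |
| 3.00 | 5 |
| 5.00 | 3 |
| 10.0 | 9 |
| 15.0 | 14 |

green run (percent of the starting material charged)

| time / s | target / % |
|---|---|
| 10.0 | 1 |
| 12.0 | 3 |
| 20.0 | 0 |
| 30.0 | 1 |
| 50.0 | 0 |
| 90.0 | 1 |

(readings scatter by 1.5 percentage points)

- given per volume of solution although it is solid: solid reagent
- the analysis behind the earlier runs scatters by 1.5 percentage points, standard deviation
- at the start none of the solid reagent is in solution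

* which flask leads in amount of target, in percent of the starting material charged ("all alike" within 1.5 percentage points) (zeta / delta / eta / beta / alpha / all alike)
* how much target is there at the end, in percent of the starting material charged: zeta
* how much target is there at the end, in percent of the starting material charged: delta
* how much target is there at the end, in percent of the starting material charged: eta
* how much target is there at the end, in percent of the starting material charged: beta
* how much target is there at the end, in percent of the starting material charged: alpha

In the blue run target stood at 14% of the charge after 15.0 min, so a line through the origin gave 0.00933 /min, the fraction of the charge turned per minute. The second way ignored the origin and took the rise from 9% to 14% between the late readings, which gave 0.0100 /min. In logarithms those readings put target at time to the power 1.09, so a straight line was fair.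

The reading at 3.00 min parted from both, giving 0.0167 /min, nearly twice the first value. But the next reading fell by 2 percentage points against a scatter of 1.5 points per reading, so I judged that early point to be the one that cheated, and I kept 0.00933 /min. The green run, at a larger charge, should then have shown 1.40% at 90.0 s. It read 1%, which agrees, but a reading that size is barely distinguishable from zero.

I then assumed, without proof from these runs, that starting material reacts pseudo-first-order: each fraction present turns over at that same rate. What then counts is when it enters. For delta and beta the mean entry falls at half of 12 min, which leaves 9.00 min of mean stay, the time from mean entry of starting material to the end. For alpha the stay is 13.5 min, and for zeta and eta it is 15 min.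

Multiplying by the rate, I reckoned 14.0% for zeta and eta, 8.40% for delta and beta, and 12.6% for alpha. Stay is 15 min for both eta and zeta, so it gives the same number for these two flasks.

The forecast differed from my slow flasks: it gave 14% for zeta, 13.5% for delta, 13.5% for eta, 13.5% for beta, 14% for alpha, and all alike, with the “rate nearly independent of how the liquids are added”.

The flasks gave 15.1% for zeta, 10.3% for delta, 16.6% for eta, 10.7% for beta and 14.6% for alpha, so eta led.

    starting material + coupling partner → target (k = 4.70 /M/min)
    second substrate + coupling partner → second product (k = 4.10 /M/min)
    second substrate → decomposition product (k = 2.30 × 10⁻⁴ /min)
    coupling partner → decomposed reagent (k = 0.140 /min)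
    solid reagent ⇌ coupling partner, rate k5*(cs5 - [coupling partner]) while solid is left; crystals form when [coupling partner] > cs5 (solubility = 9.90 mM, k = 0.140 /min)

In delta solid reagent was still dissolving at the end, with 29.0% of its own charge left, and coupling partner stood at 2.85 mM at 12.0 min and 2.75 mM at 15.0 min, while starting material and second substrate both drew on it. In eta second substrate averaged 19.1 mM over the first 12 min, against 38.1 mM in zeta, and eta ended with 3.91 mM of second product against 5.30 mM in zeta. Stay put delta at 0.600 of zeta, and the flasks gave 0.682. Delta with 34 mM of starting material keeps the stay of 9.00 min, so my reckoning stays at 8.40%; the computed result is 9.65%.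

All runs were computed with made-up constants; noise was put on by code.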